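The target in the earlier runs stopped rising with substrate still beside it: the gamma run ended at 27.0% target and 72.2% substrate. I had to judge what that stop was before trusting it at a new temperature.

in all of them: free catalyst 28 mM; second catalyst 140 mM
- gamma: substrate 2 M; partner 1.68 M; temperature 65 °C; run made earlier
- theta: substrate 1.4 M; partner 0.84 M; temperature 100 °C; run made earlier
- alder: substrate 1.4 M; partner 1.68 M; temperature 100 °C; time 4.0 h
- ash: substrate 1.4 M; partner 1.68 M; at 130 °C until 80 min, from then on at 70 °C; time 4.0 h
- oak: substrate 1.4 M; partner 1.68 M; temperature 130 °C; time 4.0 h
- larch: substrate 1.4 M; partner 1.68 M; temperature 70 °C; time 4.0 h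

| run | time / h | target / % | substrate / % |
|---|---|---|---|
| gamma | 2.50 | 21.2 | 73.0 |
| gamma | 6.00 | 26.6 | 73.0 |
| gamma | 12.0 | 26.1 | 71.9 |
| gamma | 15.0 | 27.0 | 72.2 |
| theta | 0.250 | 3.1 | 95.3 |
| theta | 0.667 | 5.3 | 94.4 |
| theta | 1.33 | 6.3 | 94.2 |
| theta | 3.00 | 5.3 | 93.6 |

(each reading ± 0.5 percentage points)

* the flask that comes out highest in amount of target, in percent of the substrate charged, or "all alike" when all lie within 1.5 percentage points (alder / ash / oak / larch / all alike)
* target at the end, in percent of the substrate charged, alder
* target at the end, in percent of the substrate charged, ash
* target at the end, in percent of the substrate charged, oak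
* target at the end, in percent of the substrate charged, larch

I tried two ways to the same number, the target in alder, which differs from the theta run by its partner charge, twice as large. The first way reads the stop as an equilibrium of substrate and partner with target. More partner then pushes the target up, to about 10.5%, twice the last theta reading.

The second way reads the stop as the end of the free catalyst. Suppose the rate is k·[substrate]·[free catalyst], with free catalyst lost at first order with constant d. The natural log of substrate charged over substrate left at the stop, L, then equals k·C/d, where C is the free catalyst charged. Partner and substrate charge do not enter, and gamma and theta share one C. From the last two readings of each run, gamma gave 0.328 and theta 0.0629. That is an energy difference of 49.5 kJ mol⁻¹ and, for alder, 6.10%.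

The two ways parted, so I looked for the one that cheats. In a single equilibrium step, each target made costs one substrate. Yet in the gamma run substrate read 73.0% and then 73.0%, while target gained 5.4 percentage points, well beyond the scatter of 0.5 points. Substrate stopped first, with something lying between it and the target, so I trusted L.

At 130 °C, the natural log of substrate charged over substrate left at the stop came to 0.0192, which means 1.90% for oak. At 70 °C, L was 0.254, which means 22.4% for larch. Theta's substrate was already at 94.4% by 0.667 h, and ash's hot stage lasted longer, in a hotter bath. So I expected ash to match oak and the cooling to bring nothing.

The forecast read the stop as an equilibrium, “though catalyst death could look the same”. It gave larch as highest, with alder 10.5%, ash 21.5%, oak 4.3% and larch 24%. We agreed on the winner but parted widely on ash.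

The flasks gave alder 5.81%, ash 1.79%, oak 1.79% and larch 21.3%, with larch highest.

    partner + second catalyst + intermediate → second catalyst + target (k = 0.0890 L² mol⁻² min⁻¹, Ea = 51.0 kJ mol⁻¹)
    free catalyst → spent catalyst (k = 0.0640 min⁻¹, Ea = 110 kJ mol⁻¹)
    substrate + free catalyst → free catalyst + intermediate (k = 0.560 L mol⁻¹ min⁻¹, Ea = 60.0 kJ mol⁻¹)
    (constants at 70 °C)

In ash, the target step had half its turnover behind it at 2.38 min, far inside the 80 min of heat. At the change, free catalyst stood at 0% and spent catalyst at 100%, and target stayed at 1.79% through 40.0 h, against 1.90% from L. A neighbouring flask, the same as ash but with 0.11 M of free catalyst, has L scaled to 0.0755, which means 7.27%, and it gave 6.85%.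

The numbers in the tables were computed on assumed constants.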